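Assumption: photoadduct 6 is drawn as the C8 epimer expected from addition of the enone to the alkene face remote from the ring methyl group; the other C8 epimer would behave the same way and converges at step 9, where C8 becomes trigonal.

## Structural features

The target is a cis-fused hydroazulene: cyclopentane ring A (C1–C2–C3–C4–C5) shares the C1–C5 bond with cycloheptene ring B (C5–C6–C7–C8=C9–C10–C1). These locants are used throughout, and α denotes the face that carries the C1 methyl group and H5. Five stereocentres form one contiguous block: quaternary C1 (methyl), C5 (H), the tertiary carbinol C4 (β-OH, α-isopropyl), C6 (α-4-hydroxybenzoyloxy) and C10 (α-tigloyloxy); in CIP terms 1R,4R,5S,6S,10R. C8 carries a methyl group on the trisubstituted C8=C9 alkene, which makes the C10 ester allylic. The fragile groups are the allylic tiglate (ionisation, allylic shift), the aryl ester with its free phenol, the tertiary alcohol 1,3 to the C6 oxygen (dehydration or retro-aldol whenever C6 is a ketone) and H5, which is epimerisable whenever C6 is a carbonyl. The real difficulty lies in the quaternary C1 wedged between C5 and C10, the cis ring fusion, telling the two secondary oxygens at C6 and C10 apart, and setting C10 next to the quaternary carbon. The key step exploits the fact that C6 and C10 are attached to the adjacent ring A atoms C5 and C1: this 1,4-dioxygen pattern across C5–C1 is what a cleaved cyclobutane-1,2-diol leaves behind, so reconnecting C6–C10 turns ring B into a cyclobutane (C1–C5–C6–C10) fused to a five-membered ring (C6–C7–C8–C9–C10). In addition, the C4 hydroxyl lies on the β face cis to both C6 and C10, so it can steer hydride to both carbonyl carbons.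

## Logic of the disconnections

23 ⇒ 22. No skeletal bond is cut; the phenolic O–H is exchanged for O–Si. The phenol is the most acidic and most nucleophilic site and would compete in both acylations, so masking it leaves one reactive hydroxyl in each earlier acylation. The forward step must use buffered fluoride so that the allylic C10 ester and the aryl ester stay in place.

22 ⇒ 19 + 20. The acyl–oxygen bond at C10 is cut. The allylic ester is the most ionisable group and should see as few later steps as possible, so it is introduced last of the two. 19 has a single secondary hydroxyl, since the C4 hydroxyl is tertiary and hindered. The forward acylation must be strong enough for a neopentyl-type allylic alcohol and must not isomerise the E-alkene of 20; this is met by the mixed anhydride 21.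

19 ⇒ 18. The C10–H bond is cut (carbinol back to enone). This reduces the C10 stereocentre to one hydride delivery next to the quaternary carbon. The forward step needs hydride on the β face, which is asked of intramolecular delivery from the C4 hydroxyl, cis-1,3 to C10 on ring A.

18 ⇒ 15. The C8=C9 π bond is removed (C8–H and C9–H restored). The alkene is placed by dehydrogenation of the C10 ketone, whose only enolisable position is C9 because C1 is quaternary, so the regiochemistry is built in and the C8 centre of 15 becomes irrelevant. The forward step (through 16 and 17) must avoid strong base, because the enone of 18 could lose the C6 ester through its γ-hydrogens.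

15 ⇒ 10 + 13, and 13 ⇒ 11. The acyl–oxygen bond at C6 is cut. In 10 the C6 hydroxyl is the only secondary alcohol while C10 is still a ketone, so the two oxygens are distinguished by oxidation level. 13 comes from 11 by silylation through 12.

10 ⇒ 9. The C6–H bond is cut. Telling C6 from C10 becomes a question of which carbonyl is β to the C4 hydroxyl, and that is C6. The forward step needs a hydride source that reacts only when delivered by a hydroxyl, and it must be fast and mild because H5 is epimerisable in 9.

9 ⇒ 7 (through 8). The C6–C10 bond is reconnected: the 1,4-diketone across C5–C1 is the cleavage product of a cis-cyclobutane-1,2-diol. The seven-membered ring disappears and is replaced by a four- and a five-membered ring, so no medium ring has to be closed. The forward demand is one of order: the diol may be unmasked only after the C4 carbonyl has gone, because a β-oxygenated cyclobutyl ketone would open by retro-aldol cleavage.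

7 ⇒ 6. The C4–isopropyl bond is cut, leaving a ketone in a rigid bicyclo[3.2.0]heptanone unit with a convex and a concave face. The forward addition must come from the convex face and must beat enolisation and reduction.

6 ⇒ 4 + 5. The C1–C10 and C5–C6 bonds are cut, which is the retro-[2+2] of the cyclobutane. Two commercial-grade five-membered rings result, and the quaternary C1 and the cis C1/C5 fusion are created in one step. The forward step needs only enantioface selection on 5, because 4 is symmetrical and ring strain enforces both cis fusions.

4 ⇒ 2 ⇒ 1. The O–Si bonds are exchanged (bulky silyl groups back to trimethylsilyl) and the C6–C10 bond, here the enediol double-bond carbons, is cut by the retro-acyloin. This leads to an acyclic diester whose ester carbons become C6 and C10 and whose methyl-bearing carbon becomes C8. The forward acyloin coupling needs in-flask trapping by Me3SiCl.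

## Other disconnections considered

Alternative 1: The cut is at C5–C1 and C5–C6, detaching the carbene carbon C5 from an aromatic ring whose six carbons become C1 and C6–C10. In the forward sense the diazoketone A1 would be decomposed by Cu(MeCN)4PF6 with a chiral bis(oxazoline) ligand (or Rh2(OAc)4 for the racemate); the carbene cyclopropanates the ipso/ortho bond and the norcaradiene opens to the azulenone A2.
- In its favour: both rings arise in one catalytic step from a flat arene; the C4 ketone, the C8 methyl group, a C8=C9 double bond and a C10 oxygen are already in place. Asymmetric intramolecular Buchner reactions of this diazoketone class are established, so on precedent for the enantioselective event it is better founded than step 3.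
- Against it here: A2 has no methyl group at C1 (an enol-ether sp2 carbon), so the quaternary centre and its cis relation to H5 would have to be built later under the control of C5 alone. C5 in A2 is a weak control element: it is α to the ketone, doubly allylic and part of a cycloheptatriene–norcaradiene equilibrium, so racemisation by enolisation and acid-induced rearrangement to a 2-tetralone threaten. C6 is an alkene carbon needing a regio- and face-selective oxygenation within a triene, and A1 requires diazomethane or a diazo-transfer sequence.
- Comparison: on ring construction it is the equal of the chosen plan or better (two rings in one step against one ring plus a later cleavage). On stereochemistry it is weaker (one labile centre against the secure C1/C5 pair that relays to C4, C6 and C10). On step economy the short approach to A2 (about three steps) is offset by an estimated ten or more steps of adjustment, so no net gain is expected.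

Alternative 2: The cut is the C5–C6 bond of ring B. In the forward sense SmI2 reduces the C5–Br bond of the bromo keto aldehyde A3 to a samarium enolate of defined regiochemistry, which adds to the tethered aldehyde and gives the hydroazulene A4.
- In its favour: A4 already carries the C8=C9 alkene, the C10 oxygen with its configuration, the C6 carbinol and a C4 ketone ready for isopropyl addition. The end game (addition, two acylations, deprotection, perhaps five steps) is clearly shorter than the nine steps that follow step 3, and neither a dehydrogenation nor a differentiation of two ketones is needed; on both points it is better. No photochemistry is required, and the quaternary C1 can be set by established asymmetric conjugate addition or alkylation, at least the equal of the chosen plan on absolute control.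
- Against it here: A3 is a demanding target in itself (quaternary C1 next to the C10 carbinol, a Z-trisubstituted alkene, a β,γ-unsaturated aldehyde that drifts into conjugation, an α-bromo ketone), probably ten or more linear steps. The seven-membered ring is closed by an entropically less favourable aldol; the C5/C6 relative configuration rests on a chelated transition state and not on ring strain; and the β-hydroxy ketone A4 can revert by retro-aldol or dehydrate.
- Comparison: structurally A4 is closer to the target than 6. Mechanistically the chosen plan is more secure for C1/C5 but less secure for C10 and for the C6/C10 differentiation. In total count Alternative 2 is estimated to be longer (about sixteen to eighteen steps against twelve).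

Alternative 3: The cut is again at C5, but as a rearrangement: the C1–C5 bond is traced back to a C1–C6 bond of a decalin. In the forward sense the hydroxy mesylate A6, derived from the (R)-Wieland–Miescher ketone A5, is treated with base; the C6 alkoxide pushes, the C1–C6 bond migrates to C5 anti to the leaving group, and the two six-membered rings become the five/seven skeleton A7 with a C6 ketone.
- In its favour: the absolute configuration comes from the proline-catalysed annulation that gives A5, a scalable and reliable source, which is better than step 3 on absolute control. The shift is stereospecific (retention at the migrating C1, inversion at C5), so the cis fusion is programmed by the mesylate. In A7 the three oxygens are already differentiated (C6 ketone, C4 and C10 silyl ethers), which spares the differentiation of step 6; that too is better.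
- Against it here: A6 needs a secondary mesylate at C5 between two fully substituted carbinol carbons, which is hard to sulfonylate and to keep from eliminating. The C3–C4 bond is also antiperiplanar to the leaving group and is assisted by the C4 silyloxy oxygen, so a competing contraction is possible. The C8 methyl group has to be introduced on the decalin. A7 has a saturated C8 and its only carbonyl at C6, so direct dehydrogenation would place the alkene at C7=C8 and not C8=C9, and a transposition is needed.
- Comparison: on structure the plans are roughly equal at C4 (A7 holds it; the chosen plan sets it one step after the key step). On mechanism the ionic shift is more predictable than a new asymmetric photoreaction (better), but the alkene placement is worse than the built-in regiochemistry of step 9. On step economy about ten steps to A6 and seven or more after A7 make it longer than the chosen plan.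

Key step: step 3

## Route

Step 1
Reactants: 1 dimethyl 3-methylglutarate
Product: 2 4-methyl-1,2-bis(trimethylsilyloxy)cyclopentene
Conditions: Na, Me3SiCl, toluene, reflux
Reagents that add atoms: chlorotrimethylsilane, C[Si](C)(C)Cl
Why: Rühlmann acyloin condensation: electron transfer from sodium couples the two ester carbonyl carbons (the future C6 and C10), and Me3SiCl traps the enediolate and the methoxide so that Claisen-type side reactions are suppressed. The product has a mirror plane through C8, so no stereochemical issue arises.

Step 2
Reactants: 2 4-methyl-1,2-bis(trimethylsilyloxy)cyclopentene
Product: 4 4-methyl-1,2-bis(tert-butyldimethylsilyloxy)cyclopentene, via dilithium enediolate 3 (not isolated)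
Conditions: MeLi, THF, 0 °C to rt; then tBuMe2SiCl, DMPU, −78 °C to rt
Reagents that add atoms: tert-butyldimethylsilyl chloride, CC(C)(C)[Si](C)(C)Cl
Why: Methyllithium cleaves silyl enol ethers to lithium enolates (here both Si–O bonds, giving the enediolate 3), and the hard oxygen atoms are re-silylated by the silyl chloride in the presence of DMPU. The bulkier groups are chosen because tert-butyldimethylsilyl enol ethers tolerate the strong Lewis acid of step 3 and keep the β-silyloxy ketone 6 from losing silicon and fragmenting by retro-aldol cleavage before step 4.

Step 3
Reactants: 4 4-methyl-1,2-bis(tert-butyldimethylsilyloxy)cyclopentene; 5 3-methylcyclopent-2-en-1-one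
Product: 6 cis-anti-cis tricyclic ketone (cyclobutane C1–C5–C6–C10 between ring A and the methylcyclopentane ring C; C4 ketone; silyloxy groups at C6 and C10)
Conditions: 4 (3 equiv), AlBr3 complex of 3,3-bis(3,5-dimethylphenyl)-1-(2,4,6-trifluorophenyl)tetrahydro-1H,3H-pyrrolo[1,2-c][1,3,2]oxazaborole (50 mol%, of the handedness that delivers 6), CH2Cl2, −75 °C, hν (366 nm)
Reagents that add atoms: none
Why: Proposed new method: a cationic oxazaborolidine–AlBr3 Lewis acid bound to the carbonyl oxygen of 5 should shift the enone π–π* absorption to longer wavelength, so that 366 nm light excites the chiral complex in preference to free 5 while its aryl group screens one face of the C=C; the closest known reaction type is the enantioselective Lewis-acid-mediated intermolecular [2+2] photocycloaddition of 2-cyclohexenones (3-alkyl members included) with simple alkenes, whereas a five-membered enone and a bis(silyloxy)alkene partner are untested, the nearest support for the latter being that tert-butyldimethylsilyl and triisopropylsilyl enol ethers survive this class of Lewis acid at −78 °C in thermal cycloadditions. Mechanistically the complexed enone triplet bonds to the alkene to give a 1,4-diradical that closes after spin inversion, forming C1–C10 and C5–C6; the racemic counterpart (enone plus 1,2-bis(silyloxy)cycloalkene, later glycol cleavage as a two-carbon ring expansion) is established chemistry. The only ring closed is the cyclobutane, by intermolecular two-bond [2+2] union; it must be cis-fused to ring A because a trans-bicyclo[3.2.0]heptanone is too strained, and cis-fused to ring C because the alkene is held in a five-membered ring. C1 and C5, the two centres that persist, are therefore fixed relative to each other by ring strain (C1 methyl and H5 cis) and in the absolute sense by the catalyst, which has to direct the alkene to the Re face at the enone α-carbon (the face on which C4, C1 and H run clockwise); the enantiomer of the prolinol-derived catalyst is chosen to leave that face open. C6 and C10 follow from the anti approach of ring C (cis-anti-cis) and C8 from attack anti to its methyl group; all three are erased later. The alkene is symmetrical, so no regiochemical question arises. Excess 4 and low temperature are used to outrun photodimerisation of 5 and dark Mukaiyama–Michael addition.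

Step 4
Reactants: 6 cis-anti-cis tricyclic ketone
Product: 7 tertiary alcohol (C4 carbinol of 6 with 4α-isopropyl and 4β-hydroxyl)
Conditions: iPrMgCl, CeCl3, THF, −78 to 0 °C
Reagents that add atoms: isopropylmagnesium chloride, CC(C)[Mg]Cl
Why: Organocerium 1,2-addition to a hindered, enolisable ketone: the cerium reagent is far less basic than the Grignard reagent, which suppresses enolisation towards C3 and β-hydride reduction. The nucleophile should enter on the exo (α) face of the bicyclo[3.2.0]heptanone unit because the endo face is covered by the cyclobutane and its C6 silyloxy group, which sets C4 with isopropyl α and hydroxyl β. A possible O-to-O silyl shift in the alkoxide is harmless because all silyl groups leave in step 5.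

Step 5
Reactants: 7 tertiary alcohol
Product: 9 hydroxy diketone (4β-hydroxy-4α-isopropyl-1α,8-dimethyl-cis-hydroazulane-6,10-dione), via triol 8 (not isolated)
Conditions: Bu4NF, THF, 0 to 40 °C; aqueous work-up; then Pb(OAc)4, CH2Cl2, −20 to 0 °C
Reagents that add atoms: none
Why: Fluoride removes both tertiary silyl ethers only now, when no C4 carbonyl remains that could trigger de Mayo-type retro-aldol opening; the cis-1,2-diol of the strained cyclobutane then forms a cyclic lead diester and fragments (Criegee glycol cleavage), breaking C6–C10 and merging the four- and five-membered rings into ring B. The isolated C4 hydroxyl is not a glycol partner and no stereocentre is touched; 9 is kept cold and neutral and used at once because H5 is now α to the C6 carbonyl.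

Step 6
Reactants: 9 hydroxy diketone
Product: 10 diol ketone (4β,6α-dihydroxy-10-ketone)
Conditions: Me4NBH(OAc)3, MeCN–AcOH, −40 to −20 °C
Reagents that add atoms: none
Why: Evans–Saksena hydroxyl-directed reduction: the C4 hydroxyl exchanges onto boron and hydride is delivered through a six-membered transition state to the C6 carbonyl on the face where C4 lies (β), giving the 6α-alcohol, anti to the C4 oxygen. The C10 ketone is 1,4 to the hydroxyl and flanked by the quaternary C1, and ketones without a β-hydroxyl are inert to triacetoxyborohydride at this temperature, so the two carbonyl groups are told apart here; the new carbinol also ends the epimerisability of C5.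

Step 7
Reactants: 11 4-hydroxybenzoic acid
Product: 13 4-(tert-butyldimethylsilyloxy)benzoic acid, via bis-silyl derivative 12 (not isolated)
Conditions: tBuMe2SiCl, imidazole, DMF, rt; then AcOH–THF–H2O, rt
Reagents that add atoms: tert-butyldimethylsilyl chloride, CC(C)(C)[Si](C)(C)Cl
Why: Silylation of both the phenol and the acid, then selective hydrolysis of the far more labile silyl ester; the aryl silyl ether survives dilute acetic acid. The masked phenol cannot compete as a nucleophile in steps 8 and 11.

Step 8
Reactants: 10 diol ketone; 13 4-(tert-butyldimethylsilyloxy)benzoic acid
Product: 15 C6 aroyl ester (6α-[4-(tert-butyldimethylsilyloxy)benzoyloxy]-4β-hydroxy-10-ketone), via mixed anhydride 14 (not isolated)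
Conditions: 13, 2,4,6-Cl3C6H2COCl, Et3N, toluene, rt; then 10, DMAP, rt to 50 °C
Reagents that add atoms: none
Why: Yamaguchi esterification: DMAP attacks the mixed anhydride 14 at the unhindered aroyl carbonyl and the acylpyridinium ion acylates the only secondary hydroxyl of 10, while the tertiary C4 hydroxyl does not react. Any transannular hemiketal between the C6 hydroxyl and the C10 carbonyl is in equilibrium with the open form and is drained by the acylation.

Step 9
Reactants: 15 C6 aroyl ester
Product: 18 enone (6α-aroyloxy-4β-hydroxy-hydroazul-8-en-10-one), via silyl enol ether 16 (not isolated), via silylated enone 17 (not isolated)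
Conditions: Me3SiOTf, Et3N, CH2Cl2, 0 °C; then Pd(OAc)2, MeCN, rt; then PPTS, MeOH, 0 °C
Reagents that add atoms: none
Why: Saegusa–Ito oxidation: soft enolisation can only go towards C9 because C1 is quaternary (the C4 hydroxyl is silylated at the same time), and Pd(OAc)2 converts the silyl enol ether into a palladium enolate that loses its only β-hydrogen (on C8) to give the C8=C9 enone, so both C8 epimers converge. Brief acid methanolysis then frees the tertiary C4 hydroxyl (the aryl silyl ether is stable to it), which is needed as the directing group in step 10; strong base is avoided throughout because the γ-hydrogens at C7 of the enone could expel the C6 ester.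

Step 10
Reactants: 18 enone
Product: 19 allylic alcohol (10α-hydroxy-hydroazul-8-ene)
Conditions: Me4NBH(OAc)3, MeCN–AcOH, 0 °C to rt
Reagents that add atoms: none
Why: Hydroxyl-directed triacetoxyborohydride reduction, applied to a 1,4-related hydroxy enone held in proximity by ring A: the C4 hydroxyl is the only free hydroxyl, it is cis-1,3 to C10, and in the ring B conformer that places C4 pseudo-axial over the enone it can hand hydride to the β face of the carbonyl carbon through a seven-membered transition state, giving the 10α-alcohol by 1,2-reduction. Enones without a neighbouring hydroxyl are not reduced by this reagent, so the background attack on the α face that an external hydride is expected to prefer is suppressed.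

Step 11
Reactants: 19 allylic alcohol; 20 tiglic acid
Product: 22 tiglate (10α-tigloyloxy compound with silylated phenol), via mixed anhydride 21 (not isolated)
Conditions: 20, 2,4,6-Cl3C6H2COCl, Et3N, toluene, rt; then 19, DMAP, 60 °C
Reagents that add atoms: none
Why: Yamaguchi esterification through the mixed anhydride 21: DMAP-mediated acyl transfer is strong enough for the neopentyl-type allylic alcohol, retains the C10 configuration because the C–O bond is not broken, and does not isomerise the E-alkene of the tigloyl group. The tertiary C4 hydroxyl stays free.

Step 12
Reactants: 22 tiglate
Product: 23 target compound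
Conditions: Bu4NF, AcOH, THF, 0 °C
Reagents that add atoms: none
Why: Aryl silyl ethers are cleaved rapidly by fluoride; buffering with acetic acid keeps the medium from becoming basic, so neither ester is cleaved or migrates and the allylic tiglate is not ionised.

## Compound list

1 | dimethyl 3-methylglutarate | COC(=O)CC(C)CC(=O)OC | starting material
2 | 4-methyl-1,2-bis(trimethylsilyloxy)cyclopentene | CC1CC(O[Si](C)(C)C)=C(O[Si](C)(C)C)C1 | intermediate
3 | dilithium 4-methylcyclopent-1-ene-1,2-diolate | CC1CC([O-])=C([O-])C1.[Li+].[Li+] | intermediate
4 | 4-methyl-1,2-bis(tert-butyldimethylsilyloxy)cyclopentene | CC1CC(O[Si](C)(C)C(C)(C)C)=C(O[Si](C)(C)C(C)(C)C)C1 | intermediate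
5 | 3-methylcyclopent-2-en-1-one | CC1=CC(=O)CC1 | starting material
6 | cis-anti-cis photoadduct (target locants): 6,10-bis(tert-butyldimethylsilyloxy)-1,8-dimethyl 5-4-5 tricyclic 4-ketone; cyclobutane C1–C5–C6–C10; C1 methyl and H5 cis; rings A and C on opposite faces of the cyclobutane; both silyloxy groups on the ring A side; C8 methyl cis to the silyloxy groups; C1 R, C5 S | CC(C)(C)[Si](C)(C)O[C@@]12C[C@@H](C)C[C@]1(O[Si](C)(C)C(C)(C)C)[C@@H]3[C@@]2(C)CCC3=O | intermediate
7 | tertiary alcohol from 6: C4 carbinol, isopropyl on the exo (α) face cis to H5, hydroxyl on the endo (β) face | CC(C)(C)[Si](C)(C)O[C@@]12C[C@@H](C)C[C@]1(O[Si](C)(C)C(C)(C)C)[C@@H]3[C@@]2(C)CC[C@@]3(O)C(C)C | intermediate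
8 | 4β,6,10-triol (7 without its silyl groups; cis-cyclobutane-1,2-diol) | O[C@@]12C[C@@H](C)C[C@]1(O)[C@@H]3[C@@]2(C)CC[C@@]3(O)C(C)C | intermediate
9 | 4β-hydroxy-4α-isopropyl-1α,8β-dimethyl-cis-bicyclo[5.3.0]decane-6,10-dione (target locants, H5 α) | O=C1C[C@@H](C)CC(=O)[C@@H]2[C@@]1(C)CC[C@@]2(O)C(C)C | intermediate
10 | 4β,6α-dihydroxy-4α-isopropyl-1α,8β-dimethyl-cis-bicyclo[5.3.0]decan-10-one | O=C1C[C@@H](C)C[C@H](O)[C@@H]2[C@@]1(C)CC[C@@]2(O)C(C)C | intermediate
11 | 4-hydroxybenzoic acid | O=C(O)c1ccc(O)cc1 | starting material
12 | tert-butyldimethylsilyl 4-(tert-butyldimethylsilyloxy)benzoate | CC(C)(C)[Si](C)(C)OC(=O)c1ccc(O[Si](C)(C)C(C)(C)C)cc1 | intermediate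
13 | 4-(tert-butyldimethylsilyloxy)benzoic acid | CC(C)(C)[Si](C)(C)Oc1ccc(cc1)C(=O)O | intermediate
14 | 4-(tert-butyldimethylsilyloxy)benzoic 2,4,6-trichlorobenzoic anhydride | CC(C)(C)[Si](C)(C)Oc1ccc(cc1)C(=O)OC(=O)c1c(Cl)cc(Cl)cc1Cl | intermediate
15 | 6α-[4-(tert-butyldimethylsilyloxy)benzoyloxy]-4β-hydroxy-4α-isopropyl-1α,8β-dimethyl-cis-bicyclo[5.3.0]decan-10-one | O=C1C[C@@H](C)C[C@H](OC(=O)c2ccc(O[Si](C)(C)C(C)(C)C)cc2)[C@@H]2[C@@]1(C)CC[C@@]2(O)C(C)C | intermediate
16 | 10-trimethylsilyloxy-9-ene (silyl enol ether) of 15 with a 4β-trimethylsilyloxy group | C[Si](C)(C)OC1=C[C@@H](C)C[C@H](OC(=O)c2ccc(O[Si](C)(C)C(C)(C)C)cc2)[C@@H]2[C@@]1(C)CC[C@@]2(O[Si](C)(C)C)C(C)C | intermediate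
17 | 6α-aroyloxy-4β-trimethylsilyloxy-4α-isopropyl-1α,8-dimethyl-cis-bicyclo[5.3.0]dec-8-en-10-one | O=C1C=C(C)C[C@H](OC(=O)c2ccc(O[Si](C)(C)C(C)(C)C)cc2)[C@@H]2[C@@]1(C)CC[C@@]2(O[Si](C)(C)C)C(C)C | intermediate
18 | 6α-[4-(tert-butyldimethylsilyloxy)benzoyloxy]-4β-hydroxy-4α-isopropyl-1α,8-dimethyl-cis-bicyclo[5.3.0]dec-8-en-10-one | O=C1C=C(C)C[C@H](OC(=O)c2ccc(O[Si](C)(C)C(C)(C)C)cc2)[C@@H]2[C@@]1(C)CC[C@@]2(O)C(C)C | intermediate
19 | 10α-allylic alcohol: 6α-[4-(tert-butyldimethylsilyloxy)benzoyloxy]-4β,10α-dihydroxy-4α-isopropyl-1α,8-dimethyl-cis-bicyclo[5.3.0]dec-8-ene | O[C@@H]1C=C(C)C[C@H](OC(=O)c2ccc(O[Si](C)(C)C(C)(C)C)cc2)[C@@H]2[C@@]1(C)CC[C@@]2(O)C(C)C | intermediate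
20 | tiglic acid, (E)-2-methylbut-2-enoic acid | C/C=C(\C)C(=O)O | starting material
21 | tiglic 2,4,6-trichlorobenzoic anhydride | C/C=C(\C)C(=O)OC(=O)c1c(Cl)cc(Cl)cc1Cl | intermediate
22 | 10α-tiglate of 19 (phenol still silylated) | C/C=C(\C)C(=O)O[C@@H]1C=C(C)C[C@H](OC(=O)c2ccc(O[Si](C)(C)C(C)(C)C)cc2)[C@@H]2[C@@]1(C)CC[C@@]2(O)C(C)C | intermediate
23 | target: (1R,4R,5S,6S,10R)-4-hydroxy-6-(4-hydroxybenzoyloxy)-4-isopropyl-1,8-dimethyl-10-tigloyloxy-cis-bicyclo[5.3.0]dec-8-ene (target locants) | C/C=C(\C)C(=O)O[C@@H]1C=C(C)C[C@H](OC(=O)c2ccc(O)cc2)[C@@H]2[C@@]1(C)CC[C@@]2(O)C(C)C | target

## Step count and least certain steps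

Total: 12 steps. Longest linear sequence: 11 steps (steps 1–6 and 8–12, from 1 to 23); step 7 is a one-step side branch.

Step 3 (key step, proposed new method). The most likely failure is loss of enantiofacial control, because free 5 still absorbs weakly at 366 nm and gives the uncatalysed, racemic cycloaddition. The second is consumption of 4 in the dark by Lewis-acid-promoted conjugate addition or desilylation before the photoreaction can occur. Fallback with known chemistry, setting out from 4 and 5: irradiate the two without any Lewis acid (350 nm, Pyrex, CH2Cl2, −20 °C), which is the established racemic enone/bis(silyloxy)alkene photocycloaddition. This should give 6 together with an equal amount of the mirror-image photoadduct F1. The two are then separated by preparative chromatography on a chiral stationary phase (amylose tris(3,5-dimethylphenylcarbamate)), at the cost of half the material. The route is rejoined at 6.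

Step 10. Hydride delivery through the larger cyclic transition state may be too slow, leaving 18 unchanged or letting solvolysis of the allylic alcohol in acetic acid compete; the productive conformer, with C4 over the enone, may also be poorly populated. Fallback, setting out from 18: Luche reduction (NaBH4, CeCl3·7H2O, MeOH, −78 °C) with external hydride. If this enters on the α face, as expected for the conformer in which ring A covers the β face, it gives the C10-epimeric 10β-allylic alcohol F3. F3 is then esterified with 20 under Mitsunobu conditions (PPh3, diisopropyl azodicarboxylate, toluene, 0 °C), which inverts C10 and gives the tiglate directly. The route is rejoined at 22. Should the Luche reduction give 19 instead, step 11 follows as written.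

Step 6. Over-reduction is the main risk: once C6 is reduced, boron can be re-loaded on the C4 oxygen or on the new C6 oxygen and hand hydride to the C10 ketone, and H5 can epimerise before reduction if 9 is kept too long. Fallback, setting out from 9: chelation-controlled single-electron reduction with SmI2 in THF–MeOH at −78 °C. This reduces only the carbonyl that can chelate with a β-hydroxyl and is anti-selective for β-hydroxy ketones. It rejoins the route at 10 and makes no new compound (F0).

Step 4. Enolisation or β-hydride reduction may win over addition, because the carbonyl is shielded by the neighbouring endo silyloxy group and the nucleophile is secondary. Fallback, setting out from 6: add the smaller sp2 nucleophile isopropenylmagnesium bromide with CeCl3 (no β-hydride to transfer) to give the isopropenyl carbinol F2, then hydrogenate the 1,1-disubstituted alkene (H2, PtO2, EtOAc). The route is rejoined at 7.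

## Further compounds

F1 | step 3 | mirror-image photoadduct (enantiomer of 6) | CC(C)(C)[Si](C)(C)O[C@]12C[C@H](C)C[C@@]1(O[Si](C)(C)C(C)(C)C)[C@H]3[C@]2(C)CCC3=O
F2 | step 4 | isopropenyl carbinol (7 with prop-1-en-2-yl in place of isopropyl at C4) | CC(C)(C)[Si](C)(C)O[C@@]12C[C@@H](C)C[C@]1(O[Si](C)(C)C(C)(C)C)[C@@H]3[C@@]2(C)CC[C@@]3(O)C(C)=C
F0 | step 6 | none | none
F3 | step 10 | 10β-allylic alcohol (C10 epimer of 19) | O[C@H]1C=C(C)C[C@H](OC(=O)c2ccc(O[Si](C)(C)C(C)(C)C)cc2)[C@@H]2[C@@]1(C)CC[C@@]2(O)C(C)C
A1 | alternative 1 | 1-diazo-4-(2-methoxy-4-methylphenyl)butan-2-one | COc1cc(C)ccc1CCC(=O)C=[N+]=[N-]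
A2 | alternative 1 | 4-methoxy-6-methyl-3,8a-dihydroazulen-1(2H)-one (single enantiomer at C8a, the target C5) | COC1=C2CCC(=O)[C@@H]2C=CC(C)=C1
A3 | alternative 2 | 2-bromo-3-methylcyclopentanone carrying at C3 the (Z)-1-(tert-butyldimethylsilyloxy)-3-methyl-5-oxopent-2-enyl chain (target C10 to C6) | O=CC/C(C)=C\[C@@H](O[Si](C)(C)C(C)(C)C)[C@]1(C)CCC(=O)C1Br
A4 | alternative 2 | 10α-(tert-butyldimethylsilyloxy)-6α-hydroxy-1α,8-dimethyl-cis-bicyclo[5.3.0]dec-8-en-4-one (target locants) | CC(C)(C)[Si](C)(C)O[C@@H]1C=C(C)C[C@H](O)[C@@H]2[C@@]1(C)CCC2=O
A5 | alternative 3 | (R)-Wieland–Miescher ketone | O=C1CCCC2=CC(=O)CC[C@@]12C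
A6 | alternative 3 | decalin hydroxy mesylate (target locants: C6 tertiary hydroxyl at the ring fusion, C5 mesylate, C4 triethylsilyloxy and isopropyl, C10 tert-butyldimethylsilyloxy, C1 and C8 methyl) | CC(C)(C)[Si](C)(C)O[C@@H]1C[C@H](C)C[C@]2(O)[C@@H](OS(C)(=O)=O)[C@](O[Si](CC)(CC)CC)(C(C)C)CC[C@@]12C
A7 | alternative 3 | cis-fused hydroazulen-6-one with C4 triethylsilyl and C10 tert-butyldimethylsilyl ethers | CC(C)(C)[Si](C)(C)O[C@@H]1C[C@H](C)CC(=O)[C@@H]2[C@@]1(C)CC[C@@]2(O[Si](CC)(CC)CC)C(C)C
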